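The route rests on a [3+3] disconnection of the pyranone ring (ring C). C4 and C8a of the aroyl unit are 1,3-related electrophilic carbons once C8a carries fluoride ortho to the carbonyl. O1–C2–C3 is the ambident enolate of a methyl ketone. In one operation the kinetic enolate of 2-nonadecanone is C-acylated by 2-fluoro-4,6-dimethoxy-3,5-dimethylbenzoyl chloride (C3–C4), and the resulting diketonate oxygen displaces fluoride (O1–C8a), giving the complete chromone. The precursors are thus an acyclic ketone and a hexasubstituted benzoic acid, built by three directed metalations that need no regiochemical choice after the first. Catalyst-controlled copper hydride reduction then sets C2 as (S), and demethylation finishes.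

Key step: step 4

Numbering: chromanone numbering is used throughout (O1, C2, C3, C4, C4a, C5 to C8, C8a). Ring A is the benzene ring and ring C the pyranone ring.

Assumption: (R)-DTBM-SEGPHOS is taken as the ligand antipode that sends hydride to the Re face of C2 of 12. If the sense proves opposite, the (S)-ligand is used with nothing else changed.

Step 1
Reactants: 1 1-fluoro-3,5-dimethoxybenzene
Product: 3 5-fluoro-1,3-dimethoxy-2-methylbenzene, via aryllithium 2 (not isolated)
Conditions: n-BuLi (1.1 equiv), Et2O, 0 °C; then MeI, −78 °C → rt
Reagents that add atoms: iodomethane (MeI), CI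
Why: Directed ortho-metalation followed by SN2 methylation: in ether without a chelating amine or potassium alkoxide, n-BuLi is guided by coordination to the two methoxy oxygens to the C–H between them rather than to the more acidic C–H next to fluorine, and aryllithium 2, which has no ortho fluorine, cannot lose LiF before MeI traps it.

Step 2
Reactants: 3 5-fluoro-1,3-dimethoxy-2-methylbenzene
Product: 5 1-fluoro-3,5-dimethoxy-2,4-dimethylbenzene, via aryllithium 4 (not isolated)
Conditions: s-BuLi (1.1 equiv), TMEDA, THF, −78 °C; then MeI, −78 °C → rt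
Reagents that add atoms: iodomethane (MeI), CI
Why: Directed ortho-metalation followed by SN2 methylation: the two ring C–H bonds left in 3 are equivalent by symmetry and doubly activated by flanking F and OMe, so a single aryllithium 4 should form, which is kept at −78 °C to prevent loss of LiF to an aryne until MeI has reacted.

Step 3
Reactants: 5 1-fluoro-3,5-dimethoxy-2,4-dimethylbenzene
Product: 7 2-fluoro-4,6-dimethoxy-3,5-dimethylbenzoic acid, via aryllithium 6 (not isolated)
Conditions: s-BuLi (1.1 equiv), TMEDA, THF, −78 °C; then dry CO2, −78 → 0 °C; cold 1 M HCl work-up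
Reagents that add atoms: carbon dioxide, O=C=O
Why: Directed ortho-metalation followed by carboxylation: the only ring C–H of 5 lies between F and OMe, so 6 forms without a regiochemical alternative and adds to CO2, and cold dilute acid in the work-up avoids protodecarboxylation of the electron-rich acid.

Step 4
Reactants: 7 2-fluoro-4,6-dimethoxy-3,5-dimethylbenzoic acid; 8 2-nonadecanone
Product: 12 2-heptadecyl-5,7-dimethoxy-6,8-dimethyl-4H-chromen-4-one, via acid chloride 9 (not isolated), via lithium enolate 10 (not isolated), via lithium diketonate 11 (not isolated)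
Conditions: (a) 7, (COCl)2, cat. DMF, CH2Cl2, 0 °C → rt, volatiles removed; (b) 8 (2.1 equiv), LiHMDS (2.1 equiv), THF, −78 °C, then crude 9 in THF, −78 °C → rt; (c) DMF and K2CO3 added, THF distilled off, 100 °C
Reagents that add atoms: none
Why: The kinetic terminal enolate 10 attacks acid chloride 9 through carbon (Claisen-type C-acylation, C3–C4), a second equivalent of 10 deprotonates the diketone and returns any O-acylated enol ester to the C-acyl manifold to give 11, and on heating in DMF the oxygen on C2 adds to the fluorine-bearing carbon ortho to the aroyl carbonyl and fluoride leaves (SNAr, O1–C8a). The closest known reaction types are the tandem C-acylation/intramolecular O-arylation of 2-halobenzoyl chlorides with ketone or 1,3-dicarbonyl enolates and the base-mediated cyclisation of 1-(2-haloaryl)-1,3-diketones to chromones. Ring C closes as a six-membered ring by 6-endo-trig addition–elimination, the charge of the Meisenheimer-type adduct being taken up through C4a by the C4 carbonyl, and DMF with potassium ions loosens the lithium chelate so that the C3–C4 bond can rotate the oxygen toward C8a. No stereocentre is created, and C2 emerges as a planar prochiral enol-ether carbon for step 5. The step needs methyl over methylene enolisation, secured by cold kinetic deprotonation and by the hindered aroyl chloride choosing the unhindered terminus, and it needs fluoride over the other ortho methoxy group as nucleofuge, secured by the far better leaving ability of fluoride in SNAr. Only the C2 oxygen can reach ring A, because attack through C3 or through the C4 oxygen would give four-membered rings.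

Step 5
Reactants: 12 2-heptadecyl-5,7-dimethoxy-6,8-dimethyl-4H-chromen-4-one
Product: 13 (S)-2-heptadecyl-5,7-dimethoxy-6,8-dimethylchroman-4-one
Conditions: Cu(OAc)2 (5 mol %), (R)-DTBM-SEGPHOS (5.5 mol %), (EtO)2MeSiH, t-BuOH, toluene, 0 °C → rt; aq. NH4Cl work-up
Reagents that add atoms: none
Why: Copper hydride asymmetric conjugate reduction of a 2-alkylchromone: the bisphosphine-bound monovalent copper hydride formed from Cu(OAc)2 and the silane should deliver hydride to the Re face of C2 under catalyst control, which sets (S), and t-BuOH protonates the copper enolate at once so that neither 1,2-reduction nor β-elimination of the aryloxide intervenes.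

Step 6
Reactants: 13 (S)-2-heptadecyl-5,7-dimethoxy-6,8-dimethylchroman-4-one
Product: 14 (S)-2-heptadecyl-5,7-dihydroxy-6,8-dimethylchroman-4-one (target)
Conditions: BBr3 (4 equiv), CH2Cl2, −78 → 0 °C; then ice-water, neutral to acidic work-up
Reagents that add atoms: none
Why: Lewis-acid aryl methyl ether cleavage: bromide attacks the unhindered methyl carbons of the boron-bound 5-OMe (chelated to C4=O) and 7-OMe (twisted out of conjugation by two flanking methyl groups), whereas O1–C2 is a secondary, β-keto-deactivated vinylogous ester linkage that should stay intact at low temperature, so C2 keeps its configuration.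

Compound list
1 | 1-fluoro-3,5-dimethoxybenzene | COc1cc(F)cc(OC)c1 | starting material
2 | 4-fluoro-2,6-dimethoxyphenyllithium | [Li]c1c(OC)cc(F)cc1OC | intermediate
3 | 5-fluoro-1,3-dimethoxy-2-methylbenzene | Cc1c(OC)cc(F)cc1OC | intermediate
4 | 2-fluoro-4,6-dimethoxy-5-methylphenyllithium | Cc1c(OC)c([Li])c(F)cc1OC | intermediate
5 | 1-fluoro-3,5-dimethoxy-2,4-dimethylbenzene | Cc1c(OC)c(C)c(F)cc1OC | intermediate
6 | 2-fluoro-4,6-dimethoxy-3,5-dimethylphenyllithium | Cc1c(OC)c(C)c(F)c([Li])c1OC | intermediate
7 | 2-fluoro-4,6-dimethoxy-3,5-dimethylbenzoic acid | Cc1c(OC)c(C)c(F)c(C(=O)O)c1OC | intermediate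
8 | 2-nonadecanone | CCCCCCCCCCCCCCCCCC(C)=O | starting material
9 | 2-fluoro-4,6-dimethoxy-3,5-dimethylbenzoyl chloride | Cc1c(OC)c(C)c(F)c(C(=O)Cl)c1OC | intermediate
10 | lithium nonadec-1-en-2-olate | C=C(O[Li])CCCCCCCCCCCCCCCCC | intermediate
11 | lithium (Z)-1-(2-fluoro-4,6-dimethoxy-3,5-dimethylphenyl)-1-oxoicos-2-en-3-olate | CCCCCCCCCCCCCCCCC/C(O[Li])=C/C(=O)c1c(F)c(C)c(OC)c(C)c1OC | intermediate
12 | 2-heptadecyl-5,7-dimethoxy-6,8-dimethyl-4H-chromen-4-one | CCCCCCCCCCCCCCCCCC1=CC(=O)c2c(OC)c(C)c(OC)c(C)c2O1 | intermediate
13 | (S)-2-heptadecyl-5,7-dimethoxy-6,8-dimethylchroman-4-one | CCCCCCCCCCCCCCCCC[C@H]1CC(=O)c2c(OC)c(C)c(OC)c(C)c2O1 | intermediate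
14 | (S)-2-heptadecyl-5,7-dihydroxy-6,8-dimethylchroman-4-one | CCCCCCCCCCCCCCCCC[C@H]1CC(=O)c2c(O)c(C)c(O)c(C)c2O1 | target

Total step count: 6. Longest linear sequence: 6 (1 → 3 → 5 → 7 → 12 → 13 → 14).

Steps most likely to fail

Step 4.
- What may go wrong: acyl transfer to the enolate oxygen or to the internal enolate carbon; sluggish attack at the di-ortho-substituted aroyl carbon; slow fluoride displacement from the tightly chelated lithium diketonate.
- Fallback: it sets out from 5, comes back at 12, and swaps the roles of the partners so that the hindered aroyl carbon is never attacked by an enolate.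
- Compound 5 is lithiated to 6 as in step 3 and quenched with N-methoxy-N-methylacetamide to give 1-(2-fluoro-4,6-dimethoxy-3,5-dimethylphenyl)ethan-1-one F1.
- The LiHMDS enolate of F1, whose only enolisable carbon is the methyl group, is acylated with unhindered octadecanoyl chloride. Mild acid work-up gives the isolated 1-(2-fluoro-4,6-dimethoxy-3,5-dimethylphenyl)icosane-1,3-dione F2.
- F2 is then closed as its potassium salt (K2CO3, DMF, 100 °C) to 12.

Step 5.
- What may go wrong: poor facial selectivity with the long flexible chain; over-reduction of the ketone; ring opening of the copper enolate with loss of configuration.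
- Fallback: it sets out from 12, comes back at 13, and replaces conjugate hydride transfer by exhaustive asymmetric hydrogenation followed by reoxidation.
- Compound 12 is hydrogenated (H2 under pressure, toluene) over a chiral ruthenium N-heterocyclic carbene catalyst made from Ru(cod)(2-methylallyl)2, a C2-symmetric chiral imidazolinium tetrafluoroborate and KOt-Bu. The ligand antipode is chosen for (2S).
- This saturates C2=C3 and also reduces C4=O, to give (2S,4R)-2-heptadecyl-5,7-dimethoxy-6,8-dimethylchroman-4-ol F3.
- Neutral oxidation of the benzylic alcohol with MnO2 in CH2Cl2 then returns 13 without touching C2.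

Step 6.
- What may go wrong: erosion of configuration at C2 through Lewis-acid-induced enolisation and reversible opening of ring C, or cleavage of the O1–C2 bond.
- Fallback: it sets out from 12, comes back at 14, and moves the harsh demethylation ahead of the stereocentre.
- BBr3 in CH2Cl2 converts the achiral chromone 12 into 2-heptadecyl-5,7-dihydroxy-6,8-dimethyl-4H-chromen-4-one F4.
- Benzyl bromide and K2CO3 in DMF at 60 °C give 5,7-bis(benzyloxy)-2-heptadecyl-6,8-dimethyl-4H-chromen-4-one F5.
- The copper hydride reduction of step 5 gives (S)-5,7-bis(benzyloxy)-2-heptadecyl-6,8-dimethylchroman-4-one F6.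
- Neutral hydrogenolysis (H2, Pd/C, EtOAc, rt) releases 14.

Further compounds
F1 | step 4 | 1-(2-fluoro-4,6-dimethoxy-3,5-dimethylphenyl)ethan-1-one | CC(=O)c1c(F)c(C)c(OC)c(C)c1OC
F2 | step 4 | 1-(2-fluoro-4,6-dimethoxy-3,5-dimethylphenyl)icosane-1,3-dione | CCCCCCCCCCCCCCCCCC(=O)CC(=O)c1c(F)c(C)c(OC)c(C)c1OC
F3 | step 5 | (2S,4R)-2-heptadecyl-5,7-dimethoxy-6,8-dimethylchroman-4-ol | CCCCCCCCCCCCCCCCC[C@H]1C[C@@H](O)c2c(OC)c(C)c(OC)c(C)c2O1
F4 | step 6 | 2-heptadecyl-5,7-dihydroxy-6,8-dimethyl-4H-chromen-4-one | CCCCCCCCCCCCCCCCCC1=CC(=O)c2c(O)c(C)c(O)c(C)c2O1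
F5 | step 6 | 5,7-bis(benzyloxy)-2-heptadecyl-6,8-dimethyl-4H-chromen-4-one | CCCCCCCCCCCCCCCCCC1=CC(=O)c2c(OCc3ccccc3)c(C)c(OCc3ccccc3)c(C)c2O1
F6 | step 6 | (S)-5,7-bis(benzyloxy)-2-heptadecyl-6,8-dimethylchroman-4-one | CCCCCCCCCCCCCCCCC[C@H]1CC(=O)c2c(OCc3ccccc3)c(C)c(OCc3ccccc3)c(C)c2O1
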